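In this flask the capture agent and the partner each turn substrate into a product of their own.

common to all: substrate 0.087 M

| flask | partner | capture agent | free catalyst | remark | time |
|---|---|---|---|---|---|
| dawn | 1 equiv | 0.087 M | 5 mol% | run made earlier |  |
| summer | 2.2 equiv | 0.087 M | 5 mol% | run made earlier |  |
| autumn | 1.5 equiv | 0.087 M | 7.5 mol% | run made earlier |  |
| flask | 1.50 equiv | 0.0870 M | 5 mol% |  | 25 h |

- dawn (time / h: trapped intermediate / %, target / %): 1.00: 47, 45; 3.00: 44, 45; 6.00: 47, 45; 8.00: 44, 41; 12.0: 46, 47; 15.0: 46, 42; 20.0: 47, 44
- summer (time / h: trapped intermediate / %, target / %): 1.50: 27, 64; 2.50: 30, 59; 4.00: 27, 63; 6.00: 28, 62; 8.00: 28, 62; 12.0: 27, 61; 20.0: 29, 60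
- autumn (time / h: trapped intermediate / %, target / %): 4.00: 28, 64; 8.00: 28, 60; 12.0: 29, 64; 15.0: 27, 66; 20.0: 29, 68

(each reading ± 2 percentage points)



* share of trapped intermediate in trapped intermediate plus target at 20 s
* share of trapped intermediate in trapped intermediate plus target at 25 h
* which of trapped intermediate and target there is more of at 25 h

1. In the dawn and summer runs, both products stand flat within a scatter of 2 percentage points from the first reading to the last. Each of these two runs therefore reads as one split under kinetic control, not as a slow change.

2. Two rates make that split. The rate to target is taken to rise with partner equivalents E and catalyst fraction c, and the rate to trapped intermediate with capture agent. Their ratio R is target over trapped intermediate.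

3. The earlier runs charge capture agent equal to substrate, so R = s·E·c, where s is the selectivity factor. The summed readings give 19.3 for dawn, 20.0 for summer and 20.3 for autumn, with a mean reading of s = 19.8, which is R divided by E·c at that equal charge.

4. For this flask, R = 1.49, so the trapped share 1/(1+R) is 40.2%, and this reckoning puts more target than trapped intermediate.

5. At 5 mol% in this flask, s·c is 0.992, so this reckoning has partner and capture agent losing like fractions of their own charges. Their ratio then stays as charged, and this reckoning puts the same share at 20 s.

6. The forecast gave 40% at 20 s, 40% at 25 h and target ahead: "Partner and capture agent deplete proportionally".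

The flask gives 41.6% at 20 s and 39.9% at 25 h, with target at 54.2% against 36.1% of trapped intermediate. At 25 h, partner stands at 63.8% and capture agent at 63.9% of their own charges.

    substrate + free catalyst → free catalyst + open intermediate (k = 16.0 /M/s)
    free catalyst + open intermediate ⇌ catalyst intermediate (K = 8.40 /M, k = 21.0 /M/s)
    partner + catalyst intermediate → free catalyst + target (k = 1.30 /M/s)
    open intermediate + capture agent → trapped intermediate (k = 0.0360 /M/s)
    2 substrate → homo dimer (k = 0.0750 /M/s)

With capture agent at 0.35 M, s scaled by the charge ratio gives R = 0.370, a trapped share of 73.0%. That neighbour flask stands at a trapped share of 72.5% at 25 h, with trapped intermediate at 65.6% against target at 24.8%.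

The data are simulated for substances that don't exist, and the scatter is random.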